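In a one-step world each substrate goes straight to its product, and the excess in the product holds steady while both substrates stand at their charge. Here the left-handed substrate falls, so the excess must slip.

| flask | left-handed substrate | right-handed substrate | reagent | free catalyst | remark | time |
|---|---|---|---|---|---|---|
| noon | 0.20 M | 0.20 M | 0.15 M (fed, over 2.5 h) | 1 mM | run made earlier; the fed solution adds 0.10 times the starting volume |  |
| dawn | 0.20 M | 0.20 M | 0.33 M (fed, over 2.5 h) | 1 mM | run made earlier; the fed solution adds 0.10 times the starting volume |  |
| winter | 0.40 M | 0.40 M | 0.22 M (fed, over 2.5 h) | 1 mM | run made earlier; the fed solution adds 0.10 times the starting volume |  |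
| oak | 0.20 M | 0.20 M | 0.220 M (fed, over 2.5 h) | 1.0 mM | the fed solution adds 0.10 times the starting volume | 6.0 d |
| elm | 0.20 M | 0.20 M | 0.220 M (fed, over 5.0 h) | 1.0 mM | the fed solution adds 0.10 times the starting volume | 6.0 d |

| run | time / d | left-handed product / % | right-handed product / % | left-handed substrate / % |
|---|---|---|---|---|
| noon | 0.833 | 6.4 | 1.2 | 43.6 |
| noon | 1.67 | 11.0 | 0 | 38.2 |
| noon | 2.50 | 13.9 | 1.0 | 35.2 |
| noon | 3.00 | 16.0 | 0.5 | 34.3 |
| noon | 4.00 | 17.8 | 1.5 | 32.5 |
| noon | 5.00 | 19.7 | 0.7 | 31.0 |
| dawn | 0.333 | 6.0 | 0 | 44.2 |
| dawn | 0.833 | 12.9 | 0.4 | 37.2 |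
| dawn | 1.67 | 19.1 | 0.8 | 30.2 |
| dawn | 2.50 | 24.2 | 0.5 | 25.6 |
| dawn | 4.00 | 27.9 | 0.7 | 21.9 |
| dawn | 5.00 | 30.1 | 0.3 | 20.1 |
| winter | 0.417 | 4.0 | 0.8 | 46.3 |
| winter | 0.833 | 7.5 | 0 | 43.5 |
| winter | 1.25 | 9.3 | 0.5 | 40.6 |
| winter | 2.50 | 12.9 | 0.1 | 36.8 |
| winter | 5.00 | 17.2 | 0.7 | 32.3 |

(each reading ± 0.5 percentage points)

- free catalyst is single-handed; left-handed substrate and right-handed substrate are mirror images of each other, charged as a racemate, each of them at the stated concentration
- amounts are per litre of the starting volume; all of the dose is in the solution fed
- the numbers in the tables scatter with a standard deviation of 0.5 percentage points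
- steps thought possible: reagent + free catalyst -> spent catalyst; reagent + catalyst intermediate B -> free catalyst + right-handed product; 2 reagent -> homo dimer; reagent + catalyst intermediate A -> free catalyst + left-handed product; free catalyst + left-handed substrate <-> catalyst intermediate A; free catalyst + right-handed substrate <-> catalyst intermediate B; free catalyst <-> dormant form
- an excess is below zero if the other one leads

1. the flask that ends with the higher excess of left-handed product over right-handed product in the product, or "neither" when 2 percentage points or less lies between them (oak / elm / neither)
2. excess of left-handed product over right-handed product in the product at the end, oak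
3. excess of left-handed product over right-handed product in the product at the end, elm

Both product-forming steps take one reagent, so c(reagent) cancels from their ratio. I assume each intermediate follows its substrate, so right-handed product forms against left-handed product as c(right-handed substrate)/(s·c(left-handed substrate)). Hardly any right-handed substrate reacts, since its product never reads above 1.5%.

Let P be left-handed product as a fraction of both substrates charged. Replacing the falling curve by its mean makes the mean substrate ratio 1/(1 − P), so right-handed over left-handed product is q = 1/(s(1 − P)), and the excess is (1 − q)/(1 + q).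

Summed over the noon, dawn and winter tables, right-handed product gives 9.70% and left-handed product 256%, with a mean P of 15.1%. So s, the selectivity factor, the ratio of the two product rates at equal substrate concentrations, reads 31.1. It is a reading, and the right-handed values sit beside a scatter of 0.5 percentage points.

Between noon and dawn at 5.00 d, their last reading, oak's charge of reagent puts P near 23.7%; I have no reading at 6.0 d, so I take that P for oak's end, and my rule gives 91.9%. The exact mean ratio, 1.36 against 1.31, gives 91.6%, a shift smaller than the margin. Elm's feed of 5.0 h is 3.47% of the 6.0 d, so I expect the same P and the same excess in oak and elm.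

The forecast says neither, with 92% for oak and 92% for elm: “Feed time therefore barely changes the reagent history”.

The flasks give neither, with 93.4% for oak and 93.4% for elm, and left-handed product of 26.3% in oak and 26.3% in elm at 6.00 d.

    reagent + free catalyst → spent catalyst (k = 0.0731 M⁻¹ h⁻¹)
    reagent + catalyst intermediate B → free catalyst + right-handed product (k = 1.61 M⁻¹ h⁻¹)
    2 reagent → homo dimer (k = 0.0123 M⁻¹ h⁻¹)
    reagent + catalyst intermediate A → free catalyst + left-handed product (k = 78.5 M⁻¹ h⁻¹)
    free catalyst + left-handed substrate ⇌ catalyst intermediate A (K = 1.80 M⁻¹, k = 3260 M⁻¹ h⁻¹)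
    free catalyst + right-handed substrate ⇌ catalyst intermediate B (K = 2.11 M⁻¹, k = 542 M⁻¹ h⁻¹)
    free catalyst ⇌ dormant form (K = 0.338, k = 0.0409 h⁻¹)

With my s and oak's simulated left-handed product, the rule gives 91.6%, against the flask's 93.4%. A neighbouring flask, oak with 0.055 M of reagent, ends with left-handed product at 9.64%. The same rule gives it 93.1%, which is 1.5 points above the rule's value for oak. The excess in that neighbouring flask ends at 94.8%, with right-handed product at 0.257%.

Readings and results come from a simulation from invented constants, and the scatter is random.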